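## Retrosynthetic overview

1. Numbering: C1 acetoxy bridgehead, C2 guaiacyl CH, O3, C4H2, C5 bridgehead CH, C6 veratryl CH, O7, C8H2. Ring A = C1-C2-O3-C4-C5 and ring B = C5-C6-O7-C8-C1. The route rests on the run O7–C8H2–C1(OAc) in ring B. This is what a 3-acetoxy-4,5-dihydrofuran (a furanoid 2-acetoxyglycal) leaves behind once C1 has bonded to a carbon electrophile and C8 has taken up hydride, so the tertiary acetate arrives on an enol ether and no hindered alcohol has to be acylated.
2. Target ⇒ its phenol acetate (aryl acetate cleaved last) ⇒ cut C1–C2 and C2–O3. This gives the ring B enol acetate carrying a C4 triethylsilyl ether plus vanillin acetate, with C8 reduced in the same flask.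
3. Ring B enol acetate ⇒ loss of HBr from the 2-O-acetyl furanosyl bromide, which fixes the alkene at C8=C1. Enolising the corresponding furan-3-one is avoided because C5–H competes there and would expel the C4 or C6 oxygen.
4. Bromide ⇒ diacetate ⇒ lactol ⇒ α-hydroxylated trans γ-lactone ⇒ Evans syn aldol/lactonisation of the methyl succinyl imide of (S)-4-benzyl-2-oxazolidinone with veratraldehyde. This sets C5 and C6; the imide carbonyl becomes C4 and the ester carbonyl becomes C8.
5. Ring order: ring B first (step 2), ring A last (step 10).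

Key step: step 10

Remark: C8 in 11, 12, 13, F5 and F6 is an anomeric mixture and is written without configuration. This centre disappears when the C8=C1 double bond is made.

## Route

Step 1
Reactants: 1 (S)-4-benzyl-2-oxazolidinone; 2 methyl 4-chloro-4-oxobutanoate
Product: 3 methyl 4-[(4S)-4-benzyl-2-oxo-1,3-oxazolidin-3-yl]-4-oxobutanoate
Conditions: n-BuLi, THF, −78 °C; then 2, −78 → 0 °C
Reagents that add atoms: none
Why: N-Acylation of a lithiated oxazolidinone, the standard way to Evans imides: the acid chloride end of 2 reacts far faster than its methyl ester and the auxiliary stereocentre is not touched.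

Step 2
Reactants: 3 methyl 4-[(4S)-4-benzyl-2-oxo-1,3-oxazolidin-3-yl]-4-oxobutanoate; 4 veratraldehyde (3,4-dimethoxybenzaldehyde)
Product: 6 (4S)-4-benzyl-3-{[(2S,3S)-2-(3,4-dimethoxyphenyl)-5-oxooxolan-3-yl]carbonyl}-1,3-oxazolidin-2-one (trans lactone), via syn-aldol 5 (not isolated)
Conditions: n-Bu2BOSO2CF3, Et3N, CH2Cl2, −78 → 0 °C; 4, −78 → 0 °C; pH 7 buffer, MeOH, H2O2, 0 °C; crude 5, PPTS (cat.), toluene, 50 °C
Reagents that add atoms: none
Why: Evans boron syn aldol followed by lactonisation: n-Bu2BOSO2CF3/Et3N enolises only the imide to its (Z)-boron enolate, the chair transition state with the benzyl group blocking one enolate face sets C5 and C6 (both S in 5), and the C6 hydroxyl then acylates itself with the methyl ester (5-exo-trig), which puts the veratryl group and the C4 carbonyl trans on ring B, the arrangement that is also thermodynamically preferred.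

Step 3
Reactants: 6 trans lactone imide
Product: 7 (2S,3S)-2-(3,4-dimethoxyphenyl)-5-oxooxolane-3-carboxylic acid
Conditions: LiOH, H2O2, THF/H2O, 0 °C; Na2SO3; HCl to pH 2
Reagents that add atoms: hydrogen peroxide, OO (as LiOOH; supplies the acid OH)
Why: Hydroperoxide cleavage of an Evans imide: the small α-effect nucleophile LiOOH attacks the exocyclic carbonyl, C5 is not epimerised at 0 °C, and any lactone that is opened closes again to the only possible γ-lactone on acidification.

Step 4
Reactants: 7 (2S,3S)-2-(3,4-dimethoxyphenyl)-5-oxooxolane-3-carboxylic acid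
Product: 8 (4R,5S)-5-(3,4-dimethoxyphenyl)-4-(hydroxymethyl)oxolan-2-one
Conditions: BH3·SMe2, THF, 0 °C → rt; MeOH
Reagents that add atoms: none
Why: Chemoselective borane reduction: a free acid is reduced through its acyloxyborane far faster than a lactone, so only C4 reaches the alcohol stage and no stereocentre is involved.

Step 5
Reactants: 8 (4R,5S)-5-(3,4-dimethoxyphenyl)-4-(hydroxymethyl)oxolan-2-one
Product: 9 (4R,5S)-5-(3,4-dimethoxyphenyl)-4-[(triethylsilyloxy)methyl]oxolan-2-one
Conditions: Et3SiCl, imidazole, CH2Cl2, 0 °C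
Reagents that add atoms: chlorotriethylsilane, CC[Si](Cl)(CC)CC
Why: Standard silylation of a primary alcohol, carried out directly on crude 8 so that migration of the lactone to the C4 oxygen cannot set in, and it installs the silyl ether that step 10 will use as the O3 donor.

Step 6
Reactants: 9 (4R,5S)-5-(3,4-dimethoxyphenyl)-4-[(triethylsilyloxy)methyl]oxolan-2-one
Product: 10 (3S,4S,5S)-5-(3,4-dimethoxyphenyl)-3-hydroxy-4-[(triethylsilyloxy)methyl]oxolan-2-one (C1 hydroxyl trans to the C5 arm)
Conditions: KN(SiMe3)2, THF, −78 °C; 3-phenyl-2-(phenylsulfonyl)oxaziridine, −78 °C; AcOH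
Reagents that add atoms: 3-phenyl-2-(phenylsulfonyl)oxaziridine, O=S(=O)(c1ccccc1)N1OC1c1ccccc1
Why: Davis oxidation of a lactone enolate: C1 is the only acidic position, no leaving group stands β to the enolate, and the oxaziridine approaches anti to the adjacent C5 arm so that the new C1 hydroxyl is trans to it (3S), a centre that is erased again in step 9.

Step 7
Reactants: 10 α-hydroxy lactone
Product: 11 (3S,4S,5S)-5-(3,4-dimethoxyphenyl)-4-[(triethylsilyloxy)methyl]oxolane-2,3-diol (lactol, anomeric mixture)
Conditions: i-Bu2AlH (2.5 equiv), CH2Cl2, −78 °C; aq potassium sodium tartrate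
Reagents that add atoms: none
Why: Half-reduction of a γ-lactone with i-Bu2AlH: the first equivalent is consumed by the hydroxyl group, the second gives a tetrahedral aluminium hemiacetal that is stable at −78 °C, and C8 emerges as an inconsequential anomeric mixture.

Step 8
Reactants: 11 lactol diol
Product: 12 (3S,4R,5S)-5-(3,4-dimethoxyphenyl)-4-[(triethylsilyloxy)methyl]oxolane-2,3-diyl diacetate (anomeric mixture)
Conditions: Ac2O, pyridine, DMAP (cat.), CH2Cl2, 0 °C → rt
Reagents that add atoms: acetic anhydride, CC(=O)OC(C)=O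
Why: Routine peracetylation, which places the future tertiary acetate on the C1 oxygen while that oxygen is still an unhindered secondary alcohol and turns the C8 hydroxyl into a leaving group.

Step 9
Reactants: 12 furanose 1,2-diacetate
Product: 14 (2S,3R)-2-(3,4-dimethoxyphenyl)-3-[(triethylsilyloxy)methyl]-2,3-dihydrofuran-4-yl acetate (ring B enol acetate), via furanosyl bromide 13 (not isolated)
Conditions: Me3SiBr, CH2Cl2, 0 °C; evaporate; DBU, CH2Cl2, 0 °C → rt; Et3N-deactivated silica
Reagents that add atoms: bromotrimethylsilane, C[Si](C)(C)Br (bromine of 13; it leaves again with DBU)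
Why: Classical 2-acetoxyglycal synthesis: Me3SiBr exchanges only the anomeric acetate (assisted by the C1 acetate), the bromide anomers interconvert so that one with Br anti to H1 is available, and the E2 elimination with DBU can use only H1, the sole β-hydrogen, which fixes the double bond at C8=C1 and leaves C5 and C6 untouched.

Step 10
Reactants: 14 ring B enol acetate; 15 vanillin acetate (4-formyl-2-methoxyphenyl acetate)
Product: 18 (3R,3aS,6S,6aR)-3-(4-acetoxy-3-methoxyphenyl)-6-(3,4-dimethoxyphenyl)tetrahydro-1H,3H-furo[3,4-c]furan-3a-yl acetate (phenol acetate of the target), via oxocarbenium ion 16 (not isolated), via bicyclic C8 cation 17 (not isolated)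
Conditions: 15 (1.2 equiv), 2,6-di-tert-butyl-4-methylpyridine, 4 Å MS, CH2Cl2, −78 °C; Me3SiOSO2CF3 (1.2 equiv), −78 → −40 °C; then Et3SiH (3 equiv), −40 → −10 °C; aq NaHCO3
Reagents that add atoms: none
Why: Proposed new method: Me3SiOSO2CF3 joins the C4 silyl ether and aldehyde 15 to a mixed silyl acetal and ionises it (loss of Et3SiOSiMe3) to the (E)-O3=C2 oxocarbenium ion 16, C1 of the O7–C8=C1 enol ether adds to C2 in a Prins-type closure, and the resulting C8 cation 17, held as an acetoxonium ion by the C1 acetate and unable to lose a proton because C1 is now quaternary, is reduced to C8H2 by Et3SiH. The nearest known reaction types are the acid-promoted union of (2,3-dihydrofuran-3-yl)methanols and ArCH(OMe)2 to furofuran acetals that are then deoxygenated by a silane, the Me3SiOSO2CF3-mediated condensation of silyl ethers with aldehydes, the addition of halonium-type electrophiles to C2 of 2-acyloxyglycals and the Et3SiH reduction of 2-O-acetyl glycosyl cations to anhydroalditols, whereas building a quaternary acyloxy carbon by C–C bond formation in this manner has not been shown. Ring A (C1–C2–O3–C4–C5) closes 5-endo-trig with respect to the O3=C2 bond and exo with respect to the C8=C1 bond, a mode that is strained for plain alkenes but is regularly followed by oxocarbenium ions. C1 is controlled by the tether, since the C4–O3 arm stands on the face of ring B opposite to the veratryl group and is too short to reach the other face, so C2 bonds syn to C4, the fusion is cis and the acetate is pushed to the convex face beside H5 (1S). C2 is controlled by the (E) geometry of 16 together with the envelope of the closing ring in which O3 lies outside ring B, which makes the aryl group pseudo-equatorial and directs it away from the C8–O7 edge to the convex face (2R), while the other envelope would press it onto the concave face over C8. The step needs C1 and not C8 as the nucleophilic carbon, secured because the O7 alkoxy donor outweighs the acyloxy donor, and it needs hydride to reach only C8, secured by adding Et3SiH after 14 is consumed so that 16 is not reduced to a benzyl ether, while the hindered pyridine keeps triflic acid from protonating the enol ether or ionising the benzylic C6–O7 bond.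

Step 11
Reactants: 18 phenol acetate of the target
Product: 19 (3R,3aS,6S,6aR)-6-(3,4-dimethoxyphenyl)-3-(4-hydroxy-3-methoxyphenyl)tetrahydro-1H,3H-furo[3,4-c]furan-3a-yl acetate (CNP0107105.1)
Conditions: NH4OAc, MeOH/H2O (4:1), rt
Reagents that add atoms: none
Why: Chemoselective aryl acetate cleavage by near-neutral transesterification: the phenoxide is a far better leaving group than a tertiary alkoxide and the C1 acetate is neopentyl-like and shielded by both rings, so only the phenol is released and no stereocentre is at risk.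

## Compound list

1 | (S)-4-benzyl-2-oxazolidinone | O=C1N[C@@H](Cc2ccccc2)CO1 | starting material
2 | methyl 4-chloro-4-oxobutanoate | COC(=O)CCC(=O)Cl | starting material
3 | methyl 4-[(4S)-4-benzyl-2-oxo-1,3-oxazolidin-3-yl]-4-oxobutanoate | COC(=O)CCC(=O)N1[C@@H](Cc2ccccc2)COC1=O | intermediate
4 | veratraldehyde | COc1ccc(C=O)cc1OC | starting material
5 | methyl (3S,4S)-3-{[(4S)-4-benzyl-2-oxo-1,3-oxazolidin-3-yl]carbonyl}-4-(3,4-dimethoxyphenyl)-4-hydroxybutanoate (syn-aldol, not isolated) | COC(=O)C[C@H](C(=O)N1[C@@H](Cc2ccccc2)COC1=O)[C@H](O)c3ccc(OC)c(OC)c3 | intermediate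
6 | (4S)-4-benzyl-3-{[(2S,3S)-2-(3,4-dimethoxyphenyl)-5-oxooxolan-3-yl]carbonyl}-1,3-oxazolidin-2-one | O=C1C[C@H](C(=O)N2[C@@H](Cc3ccccc3)COC2=O)[C@@H](c4ccc(OC)c(OC)c4)O1 | intermediate
7 | (2S,3S)-2-(3,4-dimethoxyphenyl)-5-oxooxolane-3-carboxylic acid | O=C1C[C@H](C(=O)O)[C@@H](c2ccc(OC)c(OC)c2)O1 | intermediate
8 | (4R,5S)-5-(3,4-dimethoxyphenyl)-4-(hydroxymethyl)oxolan-2-one | O=C1C[C@H](CO)[C@@H](c2ccc(OC)c(OC)c2)O1 | intermediate
9 | (4R,5S)-5-(3,4-dimethoxyphenyl)-4-[(triethylsilyloxy)methyl]oxolan-2-one | O=C1C[C@H](CO[Si](CC)(CC)CC)[C@@H](c2ccc(OC)c(OC)c2)O1 | intermediate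
10 | (3S,4S,5S)-5-(3,4-dimethoxyphenyl)-3-hydroxy-4-[(triethylsilyloxy)methyl]oxolan-2-one | O=C1[C@@H](O)[C@H](CO[Si](CC)(CC)CC)[C@@H](c2ccc(OC)c(OC)c2)O1 | intermediate
11 | (3S,4S,5S)-5-(3,4-dimethoxyphenyl)-4-[(triethylsilyloxy)methyl]oxolane-2,3-diol (anomeric mixture) | OC1[C@@H](O)[C@H](CO[Si](CC)(CC)CC)[C@@H](c2ccc(OC)c(OC)c2)O1 | intermediate
12 | (3S,4R,5S)-5-(3,4-dimethoxyphenyl)-4-[(triethylsilyloxy)methyl]oxolane-2,3-diyl diacetate (anomeric mixture) | CC(=O)OC1[C@@H](OC(C)=O)[C@H](CO[Si](CC)(CC)CC)[C@@H](c2ccc(OC)c(OC)c2)O1 | intermediate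
13 | (3S,4R,5S)-2-bromo-5-(3,4-dimethoxyphenyl)-4-[(triethylsilyloxy)methyl]oxolan-3-yl acetate (not isolated) | BrC1[C@@H](OC(C)=O)[C@H](CO[Si](CC)(CC)CC)[C@@H](c2ccc(OC)c(OC)c2)O1 | intermediate
14 | (2S,3R)-2-(3,4-dimethoxyphenyl)-3-[(triethylsilyloxy)methyl]-2,3-dihydrofuran-4-yl acetate | CC(=O)OC1=CO[C@H](c2ccc(OC)c(OC)c2)[C@H]1CO[Si](CC)(CC)CC | intermediate
15 | vanillin acetate (4-formyl-2-methoxyphenyl acetate) | COc1cc(C=O)ccc1OC(C)=O | starting material
16 | (E)-O3=C2 oxocarbenium ion from 14 and 15 (cation shown, triflate counter-ion, not isolated) | CC(=O)OC1=CO[C@H](c2ccc(OC)c(OC)c2)[C@H]1C/[O+]=C/c3ccc(OC(C)=O)c(OC)c3 | intermediate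
17 | bicyclic O7=C8 oxocarbenium ion, in equilibrium with its acetoxonium form (cation shown, triflate counter-ion, not isolated) | COc1cc(ccc1OC(C)=O)[C@H]2OC[C@@H]3[C@@H](c4ccc(OC)c(OC)c4)[O+]=C[C@]23OC(C)=O | intermediate
18 | (3R,3aS,6S,6aR)-3-(4-acetoxy-3-methoxyphenyl)-6-(3,4-dimethoxyphenyl)tetrahydro-1H,3H-furo[3,4-c]furan-3a-yl acetate | COc1cc(ccc1OC(C)=O)[C@H]2OC[C@@H]3[C@@H](c4ccc(OC)c(OC)c4)OC[C@]23OC(C)=O | intermediate
19 | (3R,3aS,6S,6aR)-6-(3,4-dimethoxyphenyl)-3-(4-hydroxy-3-methoxyphenyl)tetrahydro-1H,3H-furo[3,4-c]furan-3a-yl acetate | COc1cc([C@H]2OC[C@@H]3[C@@H](c4ccc(OC)c(OC)c4)OC[C@]23OC(C)=O)ccc1O | target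

## Step count

Total step count: 11.
Longest linear sequence: 11 steps (1 and 2 to 19). Compounds 4 and 15 enter as purchased.

## Steps most likely to fail

**Step 10.**
- Closure onto a carbon that becomes quaternary may be slow, so that protonation of the enol ether or oligomerisation takes over.
- Facial selectivity at C2 may be poor, because the two envelopes of the closing ring differ little in energy.
- Hydride may be delivered to the acetoxonium carbon instead of C8.
- The veratryl C6–O7 bond may suffer ionic hydrogenolysis or epimerisation.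

The fallback uses known chemistry, sets out from 14 and comes back at 18. The enol acetate of 14 is methanolysed (K2CO3 cat., MeOH, 0 °C) to the ketone (4R,5S)-5-(3,4-dimethoxyphenyl)-4-[(triethylsilyloxy)methyl]oxolan-3-one F1. Its silyl ether is then submitted with 15 to the established reductive etherification (Et3SiH present from the start, Me3SiOSO2CF3 cat., CH2Cl2, −78 °C). Here hydride capture of the aldehyde-derived oxocarbenium ion is the wanted event and outruns any reaction of the hindered ketone. This gives the benzyl ether (4R,5S)-4-{[(4-acetoxy-3-methoxybenzyl)oxy]methyl}-5-(3,4-dimethoxyphenyl)oxolan-3-one F2.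

Norrish–Yang photocyclisation (hν > 300 nm, benzene) is a known route from β-(benzyloxy) ketones to 3-hydroxytetrahydrofurans. The excited C1 carbonyl abstracts the benzylic C2 hydrogen and the 1,5-biradical closes C1–C2 with cis fusion. The product is the tertiary alcohol 4-[(3R,3aS,6S,6aR)-6-(3,4-dimethoxyphenyl)-3a-hydroxytetrahydro-1H,3H-furo[3,4-c]furan-3-yl]-2-methoxyphenyl acetate F3. Forcing acetylation (Ac2O, Et3N, DMAP, CH2Cl2, reflux) then gives 18.

**Step 9.**
- Me3SiBr may remove or exchange the triethylsilyl ether.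
- Me3SiBr may open the electron-rich benzylic C6–O7 bond.
- DBU may substitute the bromide instead of eliminating.

The fallback avoids any halide Lewis acid, sets out from 10 and comes back at 14. Compound 10 is acetylated (Ac2O, pyridine) to the α-acetoxy lactone (3S,4R,5S)-5-(3,4-dimethoxyphenyl)-2-oxo-4-[(triethylsilyloxy)methyl]oxolan-3-yl acetate F4. The lactone carbonyl alone is reduced with disiamylborane, (Me2CHCHMe)2BH, in THF, the reagent of choice for acylated aldonolactones. This gives the lactol (3S,4R,5S)-5-(3,4-dimethoxyphenyl)-2-hydroxy-4-[(triethylsilyloxy)methyl]oxolan-3-yl acetate F5. Mesylation of the anomeric hydroxyl (MeSO2Cl, Et3N, CH2Cl2, −40 °C) followed by DBU eliminates to 14.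

**Step 6.**
- The enolate may add to the sulfonimine that the oxaziridine leaves behind.
- The lactone may be over-oxidised.
- Conversion may be incomplete.

The fallback brings the C1 oxygen in by alkene oxidation instead of enolate oxidation, sets out from 9 and comes back at 11. Compound 9 is half-reduced (i-Bu2AlH, CH2Cl2, −78 °C) to the lactol (4R,5S)-5-(3,4-dimethoxyphenyl)-4-[(triethylsilyloxy)methyl]oxolan-2-ol F6. This is dehydrated through its mesylate (MeSO2Cl, Et3N, CH2Cl2, −40 °C → reflux) to the enol ether (2S,3R)-2-(3,4-dimethoxyphenyl)-3-[(triethylsilyloxy)methyl]-2,3-dihydrofuran F7. Dihydroxylation (OsO4 cat., NMO, acetone/H2O) from the face anti to the C5 arm gives 11.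

## Further compounds

F1 | step 10 | (4R,5S)-5-(3,4-dimethoxyphenyl)-4-[(triethylsilyloxy)methyl]oxolan-3-one | O=C1CO[C@H](c2ccc(OC)c(OC)c2)[C@H]1CO[Si](CC)(CC)CC
F2 | step 10 | (4R,5S)-4-{[(4-acetoxy-3-methoxybenzyl)oxy]methyl}-5-(3,4-dimethoxyphenyl)oxolan-3-one | O=C1CO[C@H](c2ccc(OC)c(OC)c2)[C@H]1COCc3ccc(OC(C)=O)c(OC)c3
F3 | step 10 | 4-[(3R,3aS,6S,6aR)-6-(3,4-dimethoxyphenyl)-3a-hydroxytetrahydro-1H,3H-furo[3,4-c]furan-3-yl]-2-methoxyphenyl acetate | COc1cc(ccc1OC(C)=O)[C@H]2OC[C@@H]3[C@@H](c4ccc(OC)c(OC)c4)OC[C@]23O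
F4 | step 9 | (3S,4R,5S)-5-(3,4-dimethoxyphenyl)-2-oxo-4-[(triethylsilyloxy)methyl]oxolan-3-yl acetate | O=C1[C@@H](OC(C)=O)[C@H](CO[Si](CC)(CC)CC)[C@@H](c2ccc(OC)c(OC)c2)O1
F5 | step 9 | (3S,4R,5S)-5-(3,4-dimethoxyphenyl)-2-hydroxy-4-[(triethylsilyloxy)methyl]oxolan-3-yl acetate (anomeric mixture) | OC1[C@@H](OC(C)=O)[C@H](CO[Si](CC)(CC)CC)[C@@H](c2ccc(OC)c(OC)c2)O1
F6 | step 6 | (4R,5S)-5-(3,4-dimethoxyphenyl)-4-[(triethylsilyloxy)methyl]oxolan-2-ol (anomeric mixture) | OC1C[C@H](CO[Si](CC)(CC)CC)[C@@H](c2ccc(OC)c(OC)c2)O1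
F7 | step 6 | (2S,3R)-2-(3,4-dimethoxyphenyl)-3-[(triethylsilyloxy)methyl]-2,3-dihydrofuran | C1=CO[C@H](c2ccc(OC)c(OC)c2)[C@H]1CO[Si](CC)(CC)CC
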